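**Retrosynthetic overview**

1. The route rests on ring B. Its neighbouring carbons C8 (secondary CH3, α) and C9 (tertiary OH β, side chain α) carry hydroxyl and methyl on opposite faces. That is the arrangement produced when a C9 ketone radical anion closes onto a C8=C17 vinyl group, so ring B is made last by forming C8–C9 with SmI2.
2. The cyclisation substrate is a ring A ketone. C10 bears CH3 and the C9 acyl chain (C13 ketone masked as dioxolane), C5 bears the but-3-enyl arm, and C2=C3 is an alkene that is dihydroxylated only after ring closure.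
3. C9–C10 comes from an aldol of a ring A enolate on the face opposite the C5 arm. C5 and the C10 methyl come from a copper-catalysed asymmetric butenyl addition with enolate methylation on 4,4-dimethylcyclohexadienone. The C1 carbonyl that served both steps is then erased by Wharton transposition and a reductive alkene transposition.
4. After ring closure: α-face osmylation (C2, C3), ketal hydrolysis, Horner–Wadsworth–Emmons olefination (C13=C14) and acetylation of the C2 hydroxyl.
5. Ring order: ring A (from the commercial enone), then ring B (key step).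

Key step: step 10

Remark: carbons are numbered as in labdanes. The 2,3-diol is made after ring closure, because OsO4 would attack the terminal butenyl alkene before the hindered ring alkene; the cyclisation substrate 17 therefore carries the C2=C3 alkene and not a protected diol. Compounds 10 to 16 are carried as epimer mixtures at centres that are later made planar.

Step 1
Reactants: 1 4,4-dimethylcyclohex-2-en-1-one
Product: 2 4,4-dimethylcyclohexa-2,5-dien-1-one
Conditions: DDQ (1.3 equiv), 1,4-dioxane, reflux
Reagents that add atoms: none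
Why: Dehydrogenation of a ketone α,β to the carbonyl by DDQ (hydride abstraction from the enol) is a known way to turn this enone into the cross-conjugated dienone, and the quaternary C4 leaves no other site.

Step 2
Reactants: 2 4,4-dimethylcyclohexa-2,5-dien-1-one; 3 but-3-en-1-ylmagnesium bromide; 4 iodomethane
Product: 6 (5R,6R)-5-(but-3-en-1-yl)-4,4,6-trimethylcyclohex-2-en-1-one, via bromomagnesium dienolate 5 (not isolated)
Conditions: CuBr·SMe2 (5 mol%), (R)-1-[(S)-2-(diphenylphosphino)ferrocenyl]ethyldicyclohexylphosphine (6 mol%; ligand antipode chosen to give the 5R adduct), t-BuOMe, −75 °C, slow addition of 3; then DMPU, MeI, −75 to 0 °C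
Reagents that add atoms: but-3-en-1-ylmagnesium bromide (C=CCC[Mg]Br); iodomethane (CI)
Why: Copper-catalysed asymmetric conjugate addition of a Grignard reagent to a cyclic enone, here a desymmetrisation of the achiral dienone in which the chiral copper–diphosphine complex chooses the face of the β-carbon and so sets C5, followed by C-methylation of the magnesium enolate trans to the new chain (the methyl-bearing carbon is made planar again in step 4).

Step 3
Reactants: 6 (5R,6R)-5-(but-3-en-1-yl)-4,4,6-trimethylcyclohex-2-en-1-one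
Product: 7 (3R,4R)-4-(but-3-en-1-yl)-3,5,5-trimethyl-7-oxabicyclo[4.1.0]heptan-2-one (both epoxide diastereomers)
Conditions: 30% H2O2, NaOH (0.5 equiv), MeOH, 0 °C to rt
Reagents that add atoms: hydrogen peroxide (OO)
Why: Weitz–Scheffer epoxidation: hydroperoxide anion adds only to the electron-poor enone alkene and leaves the terminal alkene, and the epoxide configuration does not matter because C2 becomes sp2 in step 5 and the C3 carbinol is oxidised in step 6.

Step 4
Reactants: 7 (3R,4R)-4-(but-3-en-1-yl)-3,5,5-trimethyl-7-oxabicyclo[4.1.0]heptan-2-one; 8 3-(2-methyl-1,3-dioxolan-2-yl)propanal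
Product: 10 (3S,4S)-4-(but-3-en-1-yl)-3-[1-hydroxy-3-(2-methyl-1,3-dioxolan-2-yl)propyl]-3,5,5-trimethyl-7-oxabicyclo[4.1.0]heptan-2-one (both carbinol epimers; both epoxide diastereomers), via lithium enolate 9 (not isolated)
Conditions: LiN(i-Pr)2 (1.1 equiv), THF, −78 °C; then 8, −78 °C; AcOH quench at −78 °C
Reagents that add atoms: 3-(2-methyl-1,3-dioxolan-2-yl)propanal (CC1(CCC=O)OCCO1)
Why: Aldol addition of the lithium enolate formed at C10 (the epoxide carbon on the other side does not give an enolate) to the aldehyde at low temperature, the aldehyde approaching the face opposite the neighbouring C5 butenyl group so that the new quaternary centre carries methyl cis and the C9 chain trans to that group; the C9 carbinol epimers both lead on to ketone 17.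

Step 5
Reactants: 10 epoxy aldol
Product: 12 (4S,5S)-5-(but-3-en-1-yl)-4-[1-hydroxy-3-(2-methyl-1,3-dioxolan-2-yl)propyl]-4,6,6-trimethylcyclohex-2-en-1-ol (epimers at both carbinol carbons), via epoxy hydrazone 11 (not isolated)
Conditions: N2H4·H2O (3 equiv), AcOH (0.3 equiv), MeOH, 0 °C to rt, under Ar
Reagents that add atoms: none
Why: Wharton transposition: the hydrazone of the α,β-epoxy ketone opens the epoxide to a vinyl diazene that loses N2, which removes the C1 oxygen, leaves C1=C2 and puts a hydroxyl on C3 (argon excludes diimide formation that could reduce the terminal alkene).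

Step 6
Reactants: 12 allylic alcohol
Product: 13 (4S,5R)-5-(but-3-en-1-yl)-4-[1-hydroxy-3-(2-methyl-1,3-dioxolan-2-yl)propyl]-4,6,6-trimethylcyclohex-2-en-1-one (carbinol epimers)
Conditions: activated MnO2 (15 equiv), CH2Cl2, rt
Reagents that add atoms: none
Why: Activated MnO2 oxidises allylic alcohols selectively, so only the C3 hydroxyl becomes a carbonyl and the saturated C9 carbinol is kept, giving the enone transposed relative to 6.

Step 7
Reactants: 13 transposed enone
Product: 14 tosylhydrazone of 13 (C=N–NHTs at the ring carbonyl carbon; ring stereocentres unchanged)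
Conditions: TsNHNH2 (1.3 equiv), EtOH, 60 °C, no added acid
Reagents that add atoms: 4-methylbenzenesulfonohydrazide (Cc1ccc(cc1)S(=O)(=O)NN)
Why: Condensation of the conjugated ketone with the sulfonyl hydrazide, run without added acid so that the dioxolane is not exchanged, gives the α,β-unsaturated tosylhydrazone needed for reductive alkene transposition.

Step 8
Reactants: 14 tosylhydrazone
Product: 16 1-[(1S,6S)-6-(but-3-en-1-yl)-1,5,5-trimethylcyclohex-3-en-1-yl]-3-(2-methyl-1,3-dioxolan-2-yl)propan-1-ol (carbinol epimers), via allylic diazene 15 (not isolated)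
Conditions: catecholborane (3 equiv), CHCl3, 0 °C; then NaOAc·3H2O, 60 °C
Reagents that add atoms: none
Why: Catecholborane reduction of an α,β-unsaturated tosylhydrazone: hydride adds to C3, acetate triggers loss of sulfinate, and the allylic diazene delivers hydrogen to C1 in a retro-ene step with loss of N2, so the alkene ends at C2=C3 and C1 is a CH2 group.

Step 9
Reactants: 16 homoallylic alcohol
Product: 17 1-[(1S,6S)-6-(but-3-en-1-yl)-1,5,5-trimethylcyclohex-3-en-1-yl]-3-(2-methyl-1,3-dioxolan-2-yl)propan-1-one
Conditions: Dess–Martin periodinane (1.5 equiv), NaHCO3, CH2Cl2, 0 °C to rt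
Reagents that add atoms: none
Why: Dess–Martin oxidation of the hindered secondary alcohol gives the C9 ketone under buffered conditions that spare the dioxolane and both alkenes, and merges the two carbinol epimers.

Step 10
Reactants: 17 ring A keto alkene
Product: 19 (1S,2R,4aS,8aS)-2,5,5,8a-tetramethyl-1-[2-(2-methyl-1,3-dioxolan-2-yl)ethyl]-1,2,3,4,4a,5,8,8a-octahydronaphthalen-1-ol (trans-fused; 5α-H; 10β-CH3; 8α-CH3; 9β-OH; 9α-chain), via organosamarium alkoxide 18 (not isolated)
Conditions: SmI2 (3 equiv, 0.1 M in THF), HMPA (10 equiv), t-BuOH (2 equiv), THF, 0 °C to rt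
Reagents that add atoms: none
Why: SmI2–HMPA transfers one electron to the C9 ketone, the samarium ketyl adds to the internal carbon (C8) of the pendant vinyl group, and the primary C17 radical is reduced by a second SmI2 to an alkylsamarium that t-BuOH protonates to the methyl group. The closest known reaction type is the SmI2–HMPA reductive cyclisation of unactivated olefinic ketones, in which six-membered rings form more slowly than five-membered ones. Ring B closes in the 6-exo-trig mode through a chair in which both arms sit equatorial on ring A, so the ring fusion is trans. At C8 the CH2 terminus takes the equatorial (α) position, because the axial alternative would meet the axial C10 methyl group. At C9 the bulky, HMPA-solvated O–Sm group takes the equatorial (β) position on the side away from the alkene terminus, which places hydroxyl trans to the new methyl and the side chain axial (α). The step needs cyclisation to outrun simple reduction of the ketyl and needs the ketone to be the only reducible group: the ketone is too hindered for pinacol coupling and cannot enolise toward C10, the quaternary centre holds the two arms close, and the C2=C3 alkene and the dioxolane are inert to SmI2.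

Step 11
Reactants: 19 bicyclic alkene
Product: 20 (1S,2R,4aS,6S,7R,8aS)-2,5,5,8a-tetramethyl-1-[2-(2-methyl-1,3-dioxolan-2-yl)ethyl]decahydronaphthalene-1,6,7-triol (2α,3α,9β-triol in labdane numbering)
Conditions: K2OsO4·2H2O (3 mol%), NMO (1.5 equiv), THF–t-BuOH–H2O, rt
Reagents that add atoms: N-methylmorpholine N-oxide (C[N+]1([O-])CCOCC1); water (O)
Why: Catalytic OsO4 dihydroxylation with NMO of the only alkene left, a syn addition that should come from the α face of the rigid trans-decalin, away from the axial methyl groups on C10 and C4, to give the 2α,3α-diol.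

Step 12
Reactants: 20 triol ketal
Product: 21 4-[(1S,2R,4aS,6S,7R,8aS)-1,6,7-trihydroxy-2,5,5,8a-tetramethyldecahydronaphthalen-1-yl]butan-2-one
Conditions: 1 M HCl–THF (1:2), rt
Reagents that add atoms: water (O)
Why: Acid-catalysed hydrolysis of the dioxolane frees the C13 methyl ketone, which may rest partly as the five-membered hemiketal with the C9 hydroxyl, under conditions too mild to dehydrate the tertiary alcohol.

Step 13
Reactants: 21 keto triol; 22 trimethyl phosphonoacetate
Product: 23 methyl (2E)-3-methyl-5-[(1S,2R,4aS,6S,7R,8aS)-1,6,7-trihydroxy-2,5,5,8a-tetramethyldecahydronaphthalen-1-yl]pent-2-enoate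
Conditions: NaH (4.0 equiv) and 22 (4.2 equiv) premixed, THF, 0 °C; then 21, rt to 45 °C
Reagents that add atoms: trimethyl phosphonoacetate (COC(=O)CP(=O)(OC)OC)
Why: Horner–Wadsworth–Emmons olefination of the methyl ketone (through its open form) with the preformed sodium phosphonate, a base too weak to deprotonate the hydroxyl groups and so unlikely to trigger oxa-Michael closure of the C9 oxygen onto the product, giving mainly the (E)-enoate with the ester trans to the chain; the minor (Z)-isomer is removed by chromatography.

Step 14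
Reactants: 23 trihydroxy enoate; 24 acetic anhydride
Product: 25 methyl (2E)-5-[(1S,2R,4aS,6S,7R,8aS)-7-acetoxy-1,6-dihydroxy-2,5,5,8a-tetramethyldecahydronaphthalen-1-yl]-3-methylpent-2-enoate (CNP0135744.1)
Conditions: Ac2O (1.1 equiv), pyridine, CH2Cl2, 0 °C
Reagents that add atoms: acetic anhydride (CC(=O)OC(C)=O)
Why: Acetylation discriminates by hindrance: the equatorial secondary C2 hydroxyl reacts much faster than the axial C3 hydroxyl next to the gem-dimethyl carbon and the tertiary C9 hydroxyl, so one equivalent of Ac2O should give the 2-monoacetate.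

**Compound list**

1 | 4,4-dimethylcyclohex-2-en-1-one | CC1(C)CCC(=O)C=C1 | starting material
2 | 4,4-dimethylcyclohexa-2,5-dien-1-one | CC1(C)C=CC(=O)C=C1 | intermediate
3 | but-3-en-1-ylmagnesium bromide | C=CCC[Mg]Br | starting material
4 | iodomethane | CI | starting material
5 | bromomagnesium (3R)-3-(but-3-en-1-yl)-4,4-dimethylcyclohexa-1,5-dien-1-olate | C=CCC[C@@H]1C=C(O[Mg]Br)C=CC1(C)C | intermediate (not isolated)
6 | (5R,6R)-5-(but-3-en-1-yl)-4,4,6-trimethylcyclohex-2-en-1-one | C=CCC[C@H]1C(C)(C)C=CC(=O)[C@@H]1C | intermediate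
7 | (3R,4R)-4-(but-3-en-1-yl)-3,5,5-trimethyl-7-oxabicyclo[4.1.0]heptan-2-one, both epoxide diastereomers | C=CCC[C@H]1C(C)(C)C2OC2C(=O)[C@@H]1C | intermediate
8 | 3-(2-methyl-1,3-dioxolan-2-yl)propanal | CC1(CCC=O)OCCO1 | starting material
9 | lithium enolate of 7 (O–Li on the former carbonyl carbon, double bond to the methyl-bearing carbon) | C=CCC[C@@H]1C(C)=C(O[Li])C2OC2C1(C)C | intermediate (not isolated)
10 | (3S,4S)-4-(but-3-en-1-yl)-3-[1-hydroxy-3-(2-methyl-1,3-dioxolan-2-yl)propyl]-3,5,5-trimethyl-7-oxabicyclo[4.1.0]heptan-2-one, carbinol and epoxide epimers | C=CCC[C@H]1C(C)(C)C2OC2C(=O)[C@]1(C)C(O)CCC3(C)OCCO3 | intermediate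
11 | hydrazone of 10 at the ring carbonyl | C=CCC[C@H]1C(C)(C)C2OC2C(=NN)[C@]1(C)C(O)CCC3(C)OCCO3 | intermediate (not isolated)
12 | (4S,5S)-5-(but-3-en-1-yl)-4-[1-hydroxy-3-(2-methyl-1,3-dioxolan-2-yl)propyl]-4,6,6-trimethylcyclohex-2-en-1-ol, epimers at both carbinol carbons | C=CCC[C@H]1C(C)(C)C(O)C=C[C@]1(C)C(O)CCC2(C)OCCO2 | intermediate
13 | (4S,5R)-5-(but-3-en-1-yl)-4-[1-hydroxy-3-(2-methyl-1,3-dioxolan-2-yl)propyl]-4,6,6-trimethylcyclohex-2-en-1-one, carbinol epimers | C=CCC[C@H]1C(C)(C)C(=O)C=C[C@]1(C)C(O)CCC2(C)OCCO2 | intermediate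
14 | tosylhydrazone of 13 | C=CCC[C@H]1C(C)(C)C(=NNS(=O)(=O)c2ccc(C)cc2)C=C[C@]1(C)C(O)CCC3(C)OCCO3 | intermediate
15 | allylic diazene from 14 (N=NH on C3, C1=C2 alkene) | C=CCC[C@H]1C(C)(C)C(N=N)C=C[C@]1(C)C(O)CCC2(C)OCCO2 | intermediate (not isolated)
16 | 1-[(1S,6S)-6-(but-3-en-1-yl)-1,5,5-trimethylcyclohex-3-en-1-yl]-3-(2-methyl-1,3-dioxolan-2-yl)propan-1-ol, carbinol epimers | C=CCC[C@H]1C(C)(C)C=CC[C@]1(C)C(O)CCC2(C)OCCO2 | intermediate
17 | 1-[(1S,6S)-6-(but-3-en-1-yl)-1,5,5-trimethylcyclohex-3-en-1-yl]-3-(2-methyl-1,3-dioxolan-2-yl)propan-1-one | CC1(OCCO1)CCC(=O)[C@@]2(C)CC=CC(C)(C)[C@@H]2CCC=C | intermediate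
18 | cyclised organosamarium alkoxide (O–SmI2 on C9, CH2–SmI2 on C8) | CC1(OCCO1)CC[C@]2(O[Sm](I)I)[C@H](C[Sm](I)I)CC[C@H]3C(C)(C)C=CC[C@@]32C | intermediate (not isolated)
19 | (1S,2R,4aS,8aS)-2,5,5,8a-tetramethyl-1-[2-(2-methyl-1,3-dioxolan-2-yl)ethyl]-1,2,3,4,4a,5,8,8a-octahydronaphthalen-1-ol | CC1(OCCO1)CC[C@]2(O)[C@H](C)CC[C@H]3C(C)(C)C=CC[C@@]32C | intermediate
20 | (1S,2R,4aS,6S,7R,8aS)-2,5,5,8a-tetramethyl-1-[2-(2-methyl-1,3-dioxolan-2-yl)ethyl]decahydronaphthalene-1,6,7-triol | CC1(OCCO1)CC[C@]2(O)[C@H](C)CC[C@H]3C(C)(C)[C@H](O)[C@H](O)C[C@@]32C | intermediate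
21 | 4-[(1S,2R,4aS,6S,7R,8aS)-1,6,7-trihydroxy-2,5,5,8a-tetramethyldecahydronaphthalen-1-yl]butan-2-one | CC(=O)CC[C@]1(O)[C@H](C)CC[C@H]2C(C)(C)[C@H](O)[C@H](O)C[C@@]21C | intermediate
22 | trimethyl phosphonoacetate | COC(=O)CP(=O)(OC)OC | starting material
23 | methyl (2E)-3-methyl-5-[(1S,2R,4aS,6S,7R,8aS)-1,6,7-trihydroxy-2,5,5,8a-tetramethyldecahydronaphthalen-1-yl]pent-2-enoate | COC(=O)/C=C(\C)CC[C@]1(O)[C@H](C)CC[C@H]2C(C)(C)[C@H](O)[C@H](O)C[C@@]21C | intermediate
24 | acetic anhydride | CC(=O)OC(C)=O | starting material
25 | methyl (2E)-5-[(1S,2R,4aS,6S,7R,8aS)-7-acetoxy-1,6-dihydroxy-2,5,5,8a-tetramethyldecahydronaphthalen-1-yl]-3-methylpent-2-enoate (CNP0135744.1) | COC(=O)/C=C(\C)CC[C@]1(O)[C@H](C)CC[C@H]2C(C)(C)[C@H](O)[C@H](OC(C)=O)C[C@@]21C | target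

Total step count: 14.
Longest linear sequence: 14 steps (1 to 25); 3, 4, 8, 22 and 24 enter as purchased reagents.

**Steps most likely to fail**

Step 10. The 6-exo addition onto an unactivated alkene is slow, so the ketyl may take up a second electron and a proton (simple reduction to the C9 carbinol) before the C8–C9 bond forms, or the two chair modes at C9 may not be well separated. The fallback activates the acceptor. It sets out from 17: cross-metathesis with phenyl vinyl sulfone (second-generation Grubbs catalyst RuCl2(=CHPh)(PCy3)(H2IMes), CH2Cl2, 40 °C; the ring alkene is inert) should give the (E)-vinyl sulfone F1. SmI2 with MeOH in THF at −78 °C should then close ring B by ketyl addition to the sulfone-bearing alkene, giving the cyclised sulfone F2. Reductive removal of the sulfonyl group with Na(Hg), Na2HPO4 in MeOH returns to the route at 19.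

Step 2. The β-carbon is shielded by the neighbouring quaternary carbon, so facial selectivity may be poor, the Grignard reagent may add 1,2, or C-methylation of the magnesium enolate may stay incomplete. The fallback uses a zinc nucleophile and a different ligand class and separates the methylation. It sets out from 2: Cu(OTf)2 (2 mol%) with the phosphoramidite made from (S)-1,1′-bi-2-naphthol and bis[(R)-1-phenylethyl]amine (4 mol%), di(but-3-en-1-yl)zinc (from 3 and ZnCl2), toluene, −30 °C, aqueous HCl quench, should give (5R)-5-(but-3-en-1-yl)-4,4-dimethylcyclohex-2-en-1-one F3. LiN(i-Pr)2 in THF at −78 °C followed by MeI then methylates the only enolisable carbon and returns to the route at 6.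

Step 7. Condensation at the ring carbonyl, which is flanked by the gem-dimethyl carbon, may stay incomplete under the acid-free conditions, and forcing it with acid would cause loss of the dioxolane by ketal exchange. The fallback avoids hydrazone chemistry. It sets out from 13: 1,4-reduction with LiBH(s-Bu)3 (2.2 equiv, THF, −78 °C) and trapping of the enolate with N-phenylbis(trifluoromethanesulfonimide) should give the enol triflate F4 (double bond C2=C3). Reduction of the triflate with Pd(OAc)2, PPh3, HCO2H and Bu3N in DMF at 60 °C replaces OTf by H and returns to the route at 16, bypassing steps 7 and 8.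

**Further compounds**

F1 | step 10 | 1-[(1S,6S)-1,5,5-trimethyl-6-[(3E)-4-(phenylsulfonyl)but-3-en-1-yl]cyclohex-3-en-1-yl]-3-(2-methyl-1,3-dioxolan-2-yl)propan-1-one | CC1(OCCO1)CCC(=O)[C@@]2(C)CC=CC(C)(C)[C@@H]2CC/C=C/S(=O)(=O)c3ccccc3
F2 | step 10 | cyclised sulfone: 19 with CH2SO2Ph in place of the C8 methyl group (same ring configuration) | CC1(OCCO1)CC[C@]2(O)[C@H](CS(=O)(=O)c4ccccc4)CC[C@H]3C(C)(C)C=CC[C@@]32C
F3 | step 2 | (5R)-5-(but-3-en-1-yl)-4,4-dimethylcyclohex-2-en-1-one | C=CCC[C@@H]1CC(=O)C=CC1(C)C
F4 | step 7 | 5-(but-3-en-1-yl)-4-[1-hydroxy-3-(2-methyl-1,3-dioxolan-2-yl)propyl]-4,6,6-trimethylcyclohex-1-en-1-yl trifluoromethanesulfonate (ring stereocentres as in 13) | C=CCC[C@H]1C(C)(C)C(OS(=O)(=O)C(F)(F)F)=CC[C@]1(C)C(O)CCC2(C)OCCO2
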